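The retrosynthesis removes the C5' quinone oxygen of ring B (back to a 2'-phenol), re-methylates O5, opens the O1–C2 bond of pyrone ring C, re-methylates the two ortho phenols, and then cuts both aryl–carbonyl bonds, C4–C4a and C2–C1', together.
Enabling feature: ring A (oxygen on C5, C7 and C8a, acyl carbon C4 on C4a) and ring B (oxygen on C2', C4' and C6', C2 on C1') are the same 1,3,5-trioxygenated benzene acylated at one carbon. The methoxy-bearing C3 is the only atom between the acyl carbons C4 and C2, so C2–C3–C4 is a methoxymalonyl unit.
Forward: methoxymalonyl dichloride is joined to two molecules of 1,3,5-trimethoxybenzene, so rings A and B arrive ready-made. One ortho methyl ether per ketone is then cleaved, ring C closes by cyclodehydration (O1–C2), the 5-OMe is cleaved, and ring B is oxidised to the quinone last.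
Stereochemistry: the target has no stereocentre. The sp3 centres that appear on the way (C3 of the open chain, C2 and C3 of the hemiketal) vanish when ring C becomes aromatic.

Key step: step 3

Remark: flavone locants are used throughout. In ring B, C1' sits on C2, C2' carries the phenol oxygen that becomes the quinone carbonyl next to C1', C4' and C6' carry OMe, and C5' is oxidised last. 1,3-Diketones are drawn as diketo tautomers. Boron intermediates are drawn as open aryloxydichloroboranes, although they are chelated to the neighbouring carbonyl oxygen.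

Step 1
Reactants: 1 dimethyl methoxymalonate
Product: 3 methoxymalonic acid, via dipotassium methoxymalonate 2 (not isolated)
Conditions: KOH (2.5 equiv), MeOH/H2O, 0 °C to rt; then aq. HCl to pH 1 at 0 °C, EtOAc extraction
Reagents that add atoms: potassium hydroxide, [K+].[OH-]
Why: This is an ordinary ester saponification (acyl–oxygen cleavage by hydroxide) of an unhindered malonic diester, and cold acidification and cold evaporation should keep the malonic acid from decarboxylating.

Step 2
Reactants: 3 methoxymalonic acid
Product: 4 methoxymalonyl dichloride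
Conditions: (COCl)2 (2.5 equiv), DMF (cat.), CH2Cl2, 0 °C to rt; volatiles removed cold, used crude
Reagents that add atoms: oxalyl chloride, O=C(Cl)C(=O)Cl
Why: Chloroiminium-catalysed (Vilsmeier-type) acid chloride formation runs at or below room temperature and gives only gaseous by-products, so the heat-sensitive dichloride, which can lose HCl to a chlorocarbonyl ketene, needs no distillation.

Step 3
Reactants: 4 methoxymalonyl dichloride; 5 1,3,5-trimethoxybenzene (two molecules are incorporated)
Product: 7 2-methoxy-1,3-bis(2,4,6-trimethoxyphenyl)propane-1,3-dione, via monoacylated acid chloride 6 (not isolated)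
Conditions: 5 (4 equiv), SnCl4 (2.2 equiv), CH2Cl2, −40 °C, slow addition of 4, then to 0 °C; ice-water quench; surplus 5 recovered
Reagents that add atoms: none
Why: SnCl4 polarises each C–Cl bond of 4 to an acylium-type ion pair (an acylketene formed by HCl loss is an equivalent electrophile), and the arene attacks it by electrophilic aromatic substitution and rearomatises with loss of HCl, first to 6 and then to 7, which forms C4–C4a and C2–C1' in one operation. The closest known reaction type is the Friedel–Crafts diacylation of arenes by malonyl dichlorides to 1,3-diaryl-1,3-diketones. No ring is formed and no lasting stereocentre arises, because C3 of 7 carries two identical aroyl groups. Site selectivity is built into the substrates: the three CH positions of 5 are equivalent, the acylated ring is deactivated towards a second acylation, and both positions ortho to the new ketone are blocked by OMe, so indanedione closure is impossible. The selectivity that is needed is kinetic, since the second intermolecular acylation must outrun lactonisation of 6 through an ortho methoxy oxygen and CO loss from the α-methoxy acylium ion; slow addition of 4 to an excess of the very nucleophilic arene, a mild Lewis acid and low temperature favour the bimolecular path, and the cation left by CO loss would be destabilised by its flanking carbonyl group. Any ortho O-demethylation of 7 by SnCl4 would be harmless, because it only anticipates step 4.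

Step 4
Reactants: 7 2-methoxy-1,3-bis(2,4,6-trimethoxyphenyl)propane-1,3-dione
Product: 9 1,3-bis(2-hydroxy-4,6-dimethoxyphenyl)-2-methoxypropane-1,3-dione, via bis(dichloroboryl) chelate 8 (not isolated)
Conditions: BCl3 (3 equiv), CH2Cl2, −78 °C to 0 °C; then H2O
Reagents that add atoms: none
Why: In this chelation-directed aryl methyl ether cleavage, BCl3 bound to each ketone oxygen reaches one ortho OMe, chloride removes the methyl group by SN2, and the six-membered boron chelate then occupies the carbonyl, so the second ortho OMe, the para OMe and the aliphatic C3 OMe (a poorer leaving group than an aryloxide) should stay intact.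

Step 5
Reactants: 9 1,3-bis(2-hydroxy-4,6-dimethoxyphenyl)-2-methoxypropane-1,3-dione
Product: 11 2-(2-hydroxy-4,6-dimethoxyphenyl)-3,5,7-trimethoxy-4H-chromen-4-one, via 2-hydroxyflavanone hemiketal 10 (not isolated)
Conditions: p-TsOH·H2O (0.2 equiv), toluene, reflux, azeotropic removal of water
Reagents that add atoms: none
Why: This is the acid-catalysed cyclodehydration of an o-hydroxyaryl 1,3-diketone (the closing stage of the Baker–Venkataraman flavone synthesis), in which 6-exo-trig addition of a phenol to the distal ketone gives 10 and loss of water gives the aromatic 4-pyrone, and because 9 is symmetric either phenol, or any ring opening and reclosure through the 2'-OH, leads to the same flavone.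

Step 6
Reactants: 11 2-(2-hydroxy-4,6-dimethoxyphenyl)-3,5,7-trimethoxy-4H-chromen-4-one
Product: 13 5-hydroxy-2-(2-hydroxy-4,6-dimethoxyphenyl)-3,7-dimethoxy-4H-chromen-4-one, via bis(dichloroboryl) ether 12 (not isolated)
Conditions: BCl3 (2.5 equiv), CH2Cl2, −78 °C to −10 °C; then H2O
Reagents that add atoms: none
Why: This is the well-known selective peri demethylation of 5-methoxyflavones, in which one equivalent of BCl3 is taken up by the free 2'-OH and the next forms the favoured six-membered chelate between C4=O and O5, whereas the 3-OMe could only form a five-membered chelate and the 7-, 4'- and 6'-OMe groups have no neighbouring carbonyl.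

Step 7
Reactants: 13 5-hydroxy-2-(2-hydroxy-4,6-dimethoxyphenyl)-3,7-dimethoxy-4H-chromen-4-one
Product: 14 2-(5-hydroxy-3,7-dimethoxy-4-oxo-4H-chromen-2-yl)-3,5-dimethoxycyclohexa-2,5-diene-1,4-dione (CNP0259413.0)
Conditions: ON(SO3K)2 (2.5 equiv), KH2PO4 buffer (pH 6), H2O/acetone, 0 °C to rt
Reagents that add atoms: potassium nitrosodisulfonate, [K+].[K+].[O]N(S(=O)(=O)[O-])S(=O)(=O)[O-]
Why: In the Teuber oxidation one nitroxyl radical abstracts hydrogen from the electron-rich 2'-phenol, a second couples at the free para carbon C5', and loss of HN(SO3K)2 gives the p-quinone, while the 5-OH is hydrogen-bonded to C4=O on an acyl-deactivated ring and should react far more slowly.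

Compound list
1 | dimethyl methoxymalonate (dimethyl 2-methoxypropanedioate) | COC(C(=O)OC)C(=O)OC | starting material
2 | dipotassium methoxymalonate | COC(C(=O)[O-])C(=O)[O-].[K+].[K+] | intermediate
3 | methoxymalonic acid (2-methoxypropanedioic acid) | COC(C(=O)O)C(=O)O | intermediate
4 | methoxymalonyl dichloride (2-methoxypropanedioyl dichloride) | COC(C(=O)Cl)C(=O)Cl | intermediate
5 | 1,3,5-trimethoxybenzene | COc1cc(OC)cc(OC)c1 | starting material
6 | 2-methoxy-3-oxo-3-(2,4,6-trimethoxyphenyl)propanoyl chloride (racemic, enolisable centre) | COC(C(=O)Cl)C(=O)c1c(OC)cc(OC)cc1OC | intermediate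
7 | 2-methoxy-1,3-bis(2,4,6-trimethoxyphenyl)propane-1,3-dione | COC(C(=O)c1c(OC)cc(OC)cc1OC)C(=O)c1c(OC)cc(OC)cc1OC | intermediate
8 | 1,3-bis[2-(dichloroboryloxy)-4,6-dimethoxyphenyl]-2-methoxypropane-1,3-dione | COC(C(=O)c1c(OB(Cl)Cl)cc(OC)cc1OC)C(=O)c1c(OB(Cl)Cl)cc(OC)cc1OC | intermediate
9 | 1,3-bis(2-hydroxy-4,6-dimethoxyphenyl)-2-methoxypropane-1,3-dione | COC(C(=O)c1c(O)cc(OC)cc1OC)C(=O)c1c(O)cc(OC)cc1OC | intermediate
10 | 2-hydroxy-2-(2-hydroxy-4,6-dimethoxyphenyl)-3,5,7-trimethoxychroman-4-one (diastereomer mixture, both centres lost on dehydration) | COC1C(=O)c2c(OC)cc(OC)cc2OC1(O)c1c(O)cc(OC)cc1OC | intermediate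
11 | 2-(2-hydroxy-4,6-dimethoxyphenyl)-3,5,7-trimethoxy-4H-chromen-4-one | COc1cc(O)c(-c2oc3cc(OC)cc(OC)c3c(=O)c2OC)c(OC)c1 | intermediate
12 | 5-(dichloroboryloxy)-2-[2-(dichloroboryloxy)-4,6-dimethoxyphenyl]-3,7-dimethoxy-4H-chromen-4-one | COc1cc(OB(Cl)Cl)c(-c2oc3cc(OC)cc(OB(Cl)Cl)c3c(=O)c2OC)c(OC)c1 | intermediate
13 | 5-hydroxy-2-(2-hydroxy-4,6-dimethoxyphenyl)-3,7-dimethoxy-4H-chromen-4-one | COc1cc(O)c(-c2oc3cc(OC)cc(O)c3c(=O)c2OC)c(OC)c1 | intermediate
14 | 2-(5-hydroxy-3,7-dimethoxy-4-oxo-4H-chromen-2-yl)-3,5-dimethoxycyclohexa-2,5-diene-1,4-dione | COC1=CC(=O)C(c2oc3cc(OC)cc(O)c3c(=O)c2OC)=C(OC)C1=O | target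

Total step count: 7. Longest linear sequence: 7 steps (1 to 14); 5 is bought and enters at step 3.

Steps most likely to fail

1. Step 3 (double acylation). Once the first aryl–carbonyl bond is made, three processes may outrun the second intermolecular acylation. These are attack of an ortho methoxy oxygen on the remaining acid chloride (lactonisation with loss of chloromethane), loss of CO from the α-methoxy acylium ion, and ketene oligomerisation. The fallback sets out from 5 and comes back at 9. It joins the halves one bond at a time and delivers the second carbonyl intramolecularly. Compound 5 is lithiated between two methoxy groups (n-BuLi, THF, 0 °C) to 2,4,6-trimethoxyphenyllithium F1. This is acylated by N,2-dimethoxy-N-methylacetamide (Weinreb ketone synthesis, aq. HCl quench) to 2-methoxy-1-(2,4,6-trimethoxyphenyl)ethan-1-one F2. BCl3 in CH2Cl2 frees one ortho phenol of this simple monoketone and gives 1-(2-hydroxy-4,6-dimethoxyphenyl)-2-methoxyethan-1-one F3. Esterification with commercial 2,4,6-trimethoxybenzoic acid activated by (CF3CO)2O gives 3,5-dimethoxy-2-(methoxyacetyl)phenyl 2,4,6-trimethoxybenzoate F4. Baker–Venkataraman acyl migration (LiN(SiMe3)2, THF, −78 °C to rt) gives 1-(2-hydroxy-4,6-dimethoxyphenyl)-2-methoxy-3-(2,4,6-trimethoxyphenyl)propane-1,3-dione F5. A last BCl3 treatment cleaves one ortho methyl ether of the ring that is still fully methylated and delivers 9.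

2. Step 7 (quinone formation). Hydrogen abstraction and coupling at ring B may be slow, because C5' is flanked by two methoxy groups and the substrate dissolves poorly in water. Oxidation of ring A through the 5-OH (its para carbon C8 is free) or hydrolytic loss of a quinone methoxy group could then compete. The fallback sets out from 11 and comes back at 14. It carries out the oxidation while ring A has no free phenol at all. Compound 11 is treated with ON(SO3K)2 under the buffered conditions of step 7 and should give 2-(3,5,7-trimethoxy-4-oxo-4H-chromen-2-yl)-3,5-dimethoxycyclohexa-2,5-diene-1,4-dione F6. The 5-OMe is then cleaved with barely more than one equivalent of BCl3 in CH2Cl2 at −78 °C. This relies on the six-membered peri chelate at C4=O being stronger than any five-membered chelate at the quinone, and it leads to 14.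

3. Step 6 (5-O-demethylation). Ether cleavage may spread from the 5-OMe to the 3-OMe. The boron aryloxide formed at the 2'-oxygen lies next to the 3-OMe and can deliver the Lewis acid to it. The fallback sets out from 11 and comes back at 13. It removes the free phenol from play before the Lewis acid is added. Acetylation (Ac2O, pyridine) gives 2-(3,5,7-trimethoxy-4-oxo-4H-chromen-2-yl)-3,5-dimethoxyphenyl acetate F7. BCl3 in CH2Cl2 at low temperature then cleaves only the peri ether and gives 2-(5-hydroxy-3,7-dimethoxy-4-oxo-4H-chromen-2-yl)-3,5-dimethoxyphenyl acetate F8. Methanolysis (K2CO3, MeOH, rt) returns 13.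

Further compounds
F1 | step 3 | 2,4,6-trimethoxyphenyllithium | [Li]c1c(OC)cc(OC)cc1OC
F2 | step 3 | 2-methoxy-1-(2,4,6-trimethoxyphenyl)ethan-1-one | COCC(=O)c1c(OC)cc(OC)cc1OC
F3 | step 3 | 1-(2-hydroxy-4,6-dimethoxyphenyl)-2-methoxyethan-1-one | COCC(=O)c1c(O)cc(OC)cc1OC
F4 | step 3 | 3,5-dimethoxy-2-(methoxyacetyl)phenyl 2,4,6-trimethoxybenzoate | COCC(=O)c1c(OC(=O)c2c(OC)cc(OC)cc2OC)cc(OC)cc1OC
F5 | step 3 | 1-(2-hydroxy-4,6-dimethoxyphenyl)-2-methoxy-3-(2,4,6-trimethoxyphenyl)propane-1,3-dione (racemic, enolisable centre) | COC(C(=O)c1c(O)cc(OC)cc1OC)C(=O)c1c(OC)cc(OC)cc1OC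
F6 | step 7 | 2-(3,5,7-trimethoxy-4-oxo-4H-chromen-2-yl)-3,5-dimethoxycyclohexa-2,5-diene-1,4-dione | COC1=CC(=O)C(c2oc3cc(OC)cc(OC)c3c(=O)c2OC)=C(OC)C1=O
F7 | step 6 | 2-(3,5,7-trimethoxy-4-oxo-4H-chromen-2-yl)-3,5-dimethoxyphenyl acetate | CC(=O)Oc1cc(OC)cc(OC)c1-c1oc2cc(OC)cc(OC)c2c(=O)c1OC
F8 | step 6 | 2-(5-hydroxy-3,7-dimethoxy-4-oxo-4H-chromen-2-yl)-3,5-dimethoxyphenyl acetate | CC(=O)Oc1cc(OC)cc(OC)c1-c1oc2cc(OC)cc(O)c2c(=O)c1OC
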